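## Retrosynthetic overview

1. Last bond: the chalcone C=C, by Claisen–Schmidt condensation of the aryl methyl ketone with the aromatic aldehyde; both benzene rings are bought.
2. The C-3 carbinol comes from the benzofuran-3-one by hydroxyl-directed reduction. Before that, the dihydrofuran ring (the only ring made) is closed by 5-exo opening of a (2R,3S)-epoxide by the 4-phenoxide.
3. The epoxide comes from a Z-trisubstituted alkene, with the face chosen by the bought side-chain carbinol (vanadium, bishomoallylic direction). The C-3–C-2 bond is made by Nozaki–Hiyama–Kishi addition of a Z-iodoalkene (Normant carbocupration) to an aryl aldehyde.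
4. The aldehyde carbon is put on the crowded C-3 of the resorcinol ketone by an aromatic Claisen rearrangement (the key C–C bond), followed by alkene isomerisation and cleavage.
5. One stereocentre is bought in an (R)-hydroxylactone; the other three are relayed from it.

Assumption: (3R)-3-hydroxyoxolan-2-one 1 ((R)-α-hydroxy-γ-butyrolactone, made on scale from D-malic acid) is taken as a purchasable chiral-pool compound.

## Route

Step 1
Reactants: 1 (3R)-3-hydroxyoxolan-2-one
Product: 2 (3R)-4-methylpentane-1,3,4-triol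
Conditions: MeMgBr (3.5 equiv), THF, 0 °C → rt; aq. NH4Cl
Reagents that add atoms: methylmagnesium bromide, C[Mg]Br
Why: Double Grignard addition to the lactone carbonyl (the free hydroxyl is deprotonated first) gives the tertiary alcohol without touching the stereocentre, which stays R.

Step 2
Reactants: 2 (3R)-4-methylpentane-1,3,4-triol
Product: 3 2-[(4R)-2,2,5,5-tetramethyl-1,3-dioxolan-4-yl]ethan-1-ol
Conditions: 2,2-dimethoxypropane, PPTS (cat.), CH2Cl2, rt
Reagents that add atoms: 2,2-dimethoxypropane, COC(C)(C)OC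
Why: Acid-catalysed transketalisation gives the thermodynamically favoured five-membered dioxolane on the vicinal secondary/tertiary diol and leaves the primary alcohol free.

Step 3
Reactants: 3 2-[(4R)-2,2,5,5-tetramethyl-1,3-dioxolan-4-yl]ethan-1-ol
Product: 4 (4R)-4-(2-iodoethyl)-2,2,5,5-tetramethyl-1,3-dioxolane
Conditions: I2, PPh3, imidazole, CH2Cl2, 0 °C → rt
Reagents that add atoms: iodine, II
Why: Appel-type iodination, an SN2 displacement of the activated primary alcohol that is remote from the stereocentre.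

Step 4
Reactants: 4 (4R)-4-(2-iodoethyl)-2,2,5,5-tetramethyl-1,3-dioxolane; 5 propyne
Product: 9 (4R)-4-[(3Z)-4-iodo-3-methylbut-3-en-1-yl]-2,2,5,5-tetramethyl-1,3-dioxolane, via Grignard reagent 6 (not isolated), via alkylcopper 7 (not isolated), via alkenylcopper 8 (not isolated)
Conditions: Mg, Et2O; CuBr·SMe2, Et2O–Me2S, −45 °C; propyne, −25 °C; I2, −45 → 0 °C
Reagents that add atoms: iodine, II
Why: Normant carbocupration adds the alkylcopper syn across propyne (alkyl to the internal carbon, copper to the terminal one), and iodinolysis with retention gives the Z-iodoalkene with the chain cis to iodine.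

Step 5
Reactants: 10 1-(2,4-dihydroxyphenyl)ethanone; 11 3-bromoprop-1-ene
Product: 12 1-[2-hydroxy-4-(prop-2-en-1-yloxy)phenyl]ethanone
Conditions: K2CO3, acetone, reflux
Reagents that add atoms: none
Why: Williamson etherification occurs only at the 4-hydroxyl because the 2-hydroxyl is tied up in a hydrogen bond to the acetyl group.

Step 6
Reactants: 12 1-[2-hydroxy-4-(prop-2-en-1-yloxy)phenyl]ethanone
Product: 14 1-[2,4-dihydroxy-3-(prop-2-en-1-yl)phenyl]ethanone, via dienone 13 (not isolated)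
Conditions: N,N-diethylaniline, 200 °C
Reagents that add atoms: none
Why: Aromatic Claisen rearrangement ([3,3]-sigmatropic shift, then enolisation of the dienone) delivers the allyl group to C-3 rather than C-5 because the chelated 2-hydroxyacetophenone localises the ring double bond between C-3 and C-4; this makes the aryl–carbon bond that ends as the bond to C-3 of the benzofuran.

Step 7
Reactants: 14 1-[2,4-dihydroxy-3-(prop-2-en-1-yl)phenyl]ethanone
Product: 15 1-[2,4-dihydroxy-3-[(1E)-prop-1-en-1-yl]phenyl]ethanone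
Conditions: [RuClH(CO)(PPh3)3] (5 mol%), toluene, 80 °C
Reagents that add atoms: none
Why: Ruthenium hydride-catalysed alkene isomerisation (hydrometalation/β-hydride elimination) moves the double bond into conjugation with the arene.

Step 8
Reactants: 15 1-[2,4-dihydroxy-3-[(1E)-prop-1-en-1-yl]phenyl]ethanone
Product: 17 3-acetyl-2,6-dihydroxybenzaldehyde, via syn-diol 16 (not isolated)
Conditions: OsO4 (2 mol%), NaIO4 (4 equiv), 2,6-lutidine, dioxane–H2O, rt
Reagents that add atoms: sodium periodate, [Na+].[O-]I(=O)(=O)=O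
Why: Lemieux–Johnson oxidation (OsO4-catalysed dihydroxylation, then periodate glycol cleavage) cuts the propenyl group down to the aldehyde, so the carbon placed by the Claisen step becomes the future C-3.

Step 9
Reactants: 17 3-acetyl-2,6-dihydroxybenzaldehyde; 9 (4R)-4-[(3Z)-4-iodo-3-methylbut-3-en-1-yl]-2,2,5,5-tetramethyl-1,3-dioxolane
Product: 19 1-[2,4-bis[[tert-butyl(dimethyl)silyl]oxy]-3-[(2Z)-1-[[tert-butyl(dimethyl)silyl]oxy]-3-methyl-5-[(4R)-2,2,5,5-tetramethyl-1,3-dioxolan-4-yl]pent-2-en-1-yl]phenyl]ethanone (1:1 mixture of C-1 epimers), via allylic alcohol 18 (not isolated)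
Conditions: CrCl2 (8 equiv), NiCl2 (2 mol%), DMF, rt; aq. work-up; then TBSOTf (4 equiv), 2,6-lutidine, CH2Cl2, −78 → 0 °C
Reagents that add atoms: tert-butyldimethylsilyl trifluoromethanesulfonate, CC(C)(C)[Si](C)(C)OS(=O)(=O)C(F)(F)F
Why: Nozaki–Hiyama–Kishi coupling adds the alkenylchromium species (Z geometry retained) to the aldehyde in the presence of the ketone; the new carbinol forms unselectively, which is accepted because it is erased in step 12 and reset in step 13, and silylation then masks the three hydroxyls so that none of them can direct the epoxidation.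

Step 10
Reactants: 19 1-[2,4-bis[[tert-butyl(dimethyl)silyl]oxy]-3-[(2Z)-1-[[tert-butyl(dimethyl)silyl]oxy]-3-methyl-5-[(4R)-2,2,5,5-tetramethyl-1,3-dioxolan-4-yl]pent-2-en-1-yl]phenyl]ethanone
Product: 20 1-[2,4-bis[[tert-butyl(dimethyl)silyl]oxy]-3-[(2Z,6R)-1-[[tert-butyl(dimethyl)silyl]oxy]-6,7-dihydroxy-3,7-dimethyloct-2-en-1-yl]phenyl]ethanone (C-1 epimers)
Conditions: CeCl3·7H2O, oxalic acid (cat.), MeCN, rt
Reagents that add atoms: none
Why: Mild Lewis-acid ketal hydrolysis removes the acetonide while the aryl and benzylic silyl ethers survive, freeing the 6,7-diol that must direct the next step.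

Step 11
Reactants: 20 1-[2,4-bis[[tert-butyl(dimethyl)silyl]oxy]-3-[(2Z,6R)-1-[[tert-butyl(dimethyl)silyl]oxy]-6,7-dihydroxy-3,7-dimethyloct-2-en-1-yl]phenyl]ethanone
Product: 22 1-[(2S)-3,4-dihydroxy-2-[(2S,5R)-2,5,6-trihydroxy-6-methylheptan-2-yl]-2,3-dihydro-1-benzofuran-5-yl]ethanone (C-3 epimers), via epoxide 21 (not isolated)
Conditions: VO(acac)2 (10 mol%), t-BuOOH (1.5 equiv), NaOAc, CH2Cl2, 0 °C → rt; then TBAF, AcOH, THF, 0 °C → rt
Reagents that add atoms: tert-butyl hydroperoxide, CC(C)(C)OO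
Why: Hydroxyl-directed epoxidation of a bishomoallylic alcohol (Kishi chair model, C(CH3)2OH equatorial) lets the vanadate bound at the C-6 hydroxyl deliver oxygen to the face of the Z-alkene that gives the (2R,3S)-epoxide for both C-1 epimers; fluoride then frees the more acidic, non-chelated 4-phenoxide, which opens the epoxide at its secondary carbon with inversion (5-exo-tet) to set C-2 (S) and the tertiary carbinol (S).

Step 12
Reactants: 22 1-[(2S)-3,4-dihydroxy-2-[(2S,5R)-2,5,6-trihydroxy-6-methylheptan-2-yl]-2,3-dihydro-1-benzofuran-5-yl]ethanone (C-3 epimers)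
Product: 23 (2R)-5-acetyl-4-hydroxy-2-[(2S,5R)-2,5,6-trihydroxy-6-methylheptan-2-yl]-1-benzofuran-3(2H)-one
Conditions: MnO2 (excess), acetone, rt
Reagents that add atoms: none
Why: Selective MnO2 oxidation of the benzylic alcohol converts both C-3 epimers into one ketone and leaves the aliphatic secondary alcohol alone; C-2 is unchanged in space (its descriptor becomes R only through the priority change).

Step 13
Reactants: 23 (2R)-5-acetyl-4-hydroxy-2-[(2S,5R)-2,5,6-trihydroxy-6-methylheptan-2-yl]-1-benzofuran-3(2H)-one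
Product: 24 1-[(2S,3S)-3,4-dihydroxy-2-[(2S,5R)-2,5,6-trihydroxy-6-methylheptan-2-yl]-2,3-dihydro-1-benzofuran-5-yl]ethanone
Conditions: Me4NBH(OAc)3, MeCN–AcOH (1:1), −25 °C
Reagents that add atoms: none
Why: Evans–Saksena directed reduction: the acetoxyborohydride bound to the tertiary hydroxyl of the C-2 side chain delivers hydride to C-3 from the side-chain face, giving the 2,3-trans (3S) alcohol, while the chelated acetyl ketone has no such handle.

Step 14
Reactants: 24 1-[(2S,3S)-3,4-dihydroxy-2-[(2S,5R)-2,5,6-trihydroxy-6-methylheptan-2-yl]-2,3-dihydro-1-benzofuran-5-yl]ethanone; 25 4-hydroxybenzaldehyde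
Product: 26 (2E)-1-[(2S,3S)-3,4-dihydroxy-2-[(2S,5R)-2,5,6-trihydroxy-6-methylheptan-2-yl]-2,3-dihydro-1-benzofuran-5-yl]-3-(4-hydroxyphenyl)prop-2-en-1-one
Conditions: KOH (50% aq.), EtOH, rt; then aq. NH4Cl
Reagents that add atoms: none
Why: Claisen–Schmidt crossed aldol condensation with E1cB dehydration gives the E-enone; no stereocentre is involved and C-3 is no longer a ketone, so retro-aldol is not possible.

## Compound list

1 | (3R)-3-hydroxyoxolan-2-one | O[C@@H]1CCOC1=O | starting material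
2 | (3R)-4-methylpentane-1,3,4-triol | CC(C)(O)[C@H](O)CCO | intermediate
3 | 2-[(4R)-2,2,5,5-tetramethyl-1,3-dioxolan-4-yl]ethan-1-ol | CC1(C)O[C@H](CCO)C(C)(C)O1 | intermediate
4 | (4R)-4-(2-iodoethyl)-2,2,5,5-tetramethyl-1,3-dioxolane | CC1(C)O[C@H](CCI)C(C)(C)O1 | intermediate
5 | propyne | CC#C | starting material
6 | [2-[(4R)-2,2,5,5-tetramethyl-1,3-dioxolan-4-yl]ethyl]magnesium iodide | CC1(C)O[C@H](CC[Mg]I)C(C)(C)O1 | intermediate
7 | [2-[(4R)-2,2,5,5-tetramethyl-1,3-dioxolan-4-yl]ethyl]copper | CC1(C)O[C@H](CC[Cu])C(C)(C)O1 | intermediate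
8 | [(1Z)-2-methyl-4-[(4R)-2,2,5,5-tetramethyl-1,3-dioxolan-4-yl]but-1-en-1-yl]copper | CC1(C)O[C@H](CC/C(C)=C\[Cu])C(C)(C)O1 | intermediate
9 | (4R)-4-[(3Z)-4-iodo-3-methylbut-3-en-1-yl]-2,2,5,5-tetramethyl-1,3-dioxolane | CC1(C)O[C@H](CC/C(C)=C\I)C(C)(C)O1 | intermediate
10 | 1-(2,4-dihydroxyphenyl)ethanone | CC(=O)c1ccc(O)cc1O | starting material
11 | 3-bromoprop-1-ene | C=CCBr | starting material
12 | 1-[2-hydroxy-4-(prop-2-en-1-yloxy)phenyl]ethanone | CC(=O)c1ccc(OCC=C)cc1O | intermediate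
13 | 4-acetyl-5-hydroxy-6-(prop-2-en-1-yl)cyclohexa-2,4-dien-1-one | CC(=O)C1=C(O)C(CC=C)C(=O)C=C1 | intermediate
14 | 1-[2,4-dihydroxy-3-(prop-2-en-1-yl)phenyl]ethanone | CC(=O)c1ccc(O)c(CC=C)c1O | intermediate
15 | 1-[2,4-dihydroxy-3-[(1E)-prop-1-en-1-yl]phenyl]ethanone | CC(=O)c1ccc(O)c(/C=C/C)c1O | intermediate
16 | 1-[3-(1,2-dihydroxypropyl)-2,4-dihydroxyphenyl]ethanone (racemic syn-diol) | CC(=O)c1ccc(O)c(C(O)C(C)O)c1O | intermediate
17 | 3-acetyl-2,6-dihydroxybenzaldehyde | CC(=O)c1ccc(O)c(C=O)c1O | intermediate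
18 | 1-[2,4-dihydroxy-3-[(2Z)-1-hydroxy-3-methyl-5-[(4R)-2,2,5,5-tetramethyl-1,3-dioxolan-4-yl]pent-2-en-1-yl]phenyl]ethanone (C-1 epimers) | CC(=O)c1ccc(O)c(C(O)/C=C(/C)CC[C@H]2OC(C)(C)OC2(C)C)c1O | intermediate
19 | 1-[2,4-bis[[tert-butyl(dimethyl)silyl]oxy]-3-[(2Z)-1-[[tert-butyl(dimethyl)silyl]oxy]-3-methyl-5-[(4R)-2,2,5,5-tetramethyl-1,3-dioxolan-4-yl]pent-2-en-1-yl]phenyl]ethanone (C-1 epimers) | CC(=O)c1ccc(O[Si](C)(C)C(C)(C)C)c(C(O[Si](C)(C)C(C)(C)C)/C=C(/C)CC[C@H]2OC(C)(C)OC2(C)C)c1O[Si](C)(C)C(C)(C)C | intermediate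
20 | 1-[2,4-bis[[tert-butyl(dimethyl)silyl]oxy]-3-[(2Z,6R)-1-[[tert-butyl(dimethyl)silyl]oxy]-6,7-dihydroxy-3,7-dimethyloct-2-en-1-yl]phenyl]ethanone (C-1 epimers) | CC(=O)c1ccc(O[Si](C)(C)C(C)(C)C)c(C(O[Si](C)(C)C(C)(C)C)/C=C(/C)CC[C@@H](O)C(C)(C)O)c1O[Si](C)(C)C(C)(C)C | intermediate
21 | 1-[2,4-bis[[tert-butyl(dimethyl)silyl]oxy]-3-[[tert-butyl(dimethyl)silyl]oxy[(2R,3S)-3-[(3R)-3,4-dihydroxy-4-methylpentyl]-3-methyloxiran-2-yl]methyl]phenyl]ethanone (C-1 epimers) | CC(=O)c1ccc(O[Si](C)(C)C(C)(C)C)c(C(O[Si](C)(C)C(C)(C)C)[C@H]2O[C@@]2(C)CC[C@@H](O)C(C)(C)O)c1O[Si](C)(C)C(C)(C)C | intermediate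
22 | 1-[(2S)-3,4-dihydroxy-2-[(2S,5R)-2,5,6-trihydroxy-6-methylheptan-2-yl]-2,3-dihydro-1-benzofuran-5-yl]ethanone (C-3 epimers) | CC(C)(O)[C@H](O)CC[C@](C)(O)[C@H]1Oc2ccc(C(C)=O)c(O)c2C1O | intermediate
23 | (2R)-5-acetyl-4-hydroxy-2-[(2S,5R)-2,5,6-trihydroxy-6-methylheptan-2-yl]-1-benzofuran-3(2H)-one | CC(C)(O)[C@H](O)CC[C@](C)(O)[C@H]1Oc2ccc(C(C)=O)c(O)c2C1=O | intermediate
24 | 1-[(2S,3S)-3,4-dihydroxy-2-[(2S,5R)-2,5,6-trihydroxy-6-methylheptan-2-yl]-2,3-dihydro-1-benzofuran-5-yl]ethanone | CC(C)(O)[C@H](O)CC[C@](C)(O)[C@H]1Oc2ccc(C(C)=O)c(O)c2[C@@H]1O | intermediate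
25 | 4-hydroxybenzaldehyde | O=Cc1ccc(O)cc1 | starting material
26 | (2E)-1-[(2S,3S)-3,4-dihydroxy-2-[(2S,5R)-2,5,6-trihydroxy-6-methylheptan-2-yl]-2,3-dihydro-1-benzofuran-5-yl]-3-(4-hydroxyphenyl)prop-2-en-1-one (CNP0284606.1) | CC(C)(O)[C@H](O)CC[C@](C)(O)[C@H]1Oc2ccc(C(=O)/C=C/c3ccc(O)cc3)c(O)c2[C@@H]1O | target

## Step count and risks

Total steps: 14. Longest linear sequence: 10 steps (steps 1–4 then 9–14; the arene branch, steps 5–8, is also four steps and joins at step 9).

The step most likely to fail is step 11. The whole stereochemical relay rests on the vanadate at the side-chain hydroxyl reaching a trisubstituted alkene that sits next to a very crowded silyloxy(aryl)methyl carbon. The reaction may be slow, one C-1 epimer may resist the delivery face, and the hydroxy epoxide can close to a tetrahydrofuran if it is not trapped quickly. The fallback sets out from alcohol 18, taken before silylation. Its own allylic hydroxyl directs a peracid epoxidation (mCPBA, NaHCO3, CH2Cl2, 0 °C), where allylic 1,3-strain gives the threo epoxide from each C-1 epimer. This gives 1-[2,4-dihydroxy-3-[(S)-hydroxy[(2R,3S)-3-methyl-3-[2-[(4R)-2,2,5,5-tetramethyl-1,3-dioxolan-4-yl]ethyl]oxiran-2-yl]methyl]phenyl]ethanone F1 together with its diastereomer of opposite configuration at all three new centres. K2CO3 in MeOH closes both to 2,3-trans benzofurans, and 1-[(2S,3S)-3,4-dihydroxy-2-[(2S)-2-hydroxy-4-[(4R)-2,2,5,5-tetramethyl-1,3-dioxolan-4-yl]butan-2-yl]-2,3-dihydro-1-benzofuran-5-yl]ethanone F2 is separated from its diastereomer by preparative HPLC. This separation is not stereocontrolled and costs half the material. Aqueous AcOH at room temperature then removes the acetonide and the fallback rejoins the route at 24, so steps 12 and 13 are skipped.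

The second is step 9. The aldehyde carries two acidic, chelating phenols, and the free ortho-hydroxybenzylic allylic alcohol 18 can lose water to a quinone methide and cyclise to a chromene before it is silylated. The fallback sets out from 17 and masks the phenols first (TBSCl, imidazole, DMF) to give 3-acetyl-2,6-bis[[tert-butyl(dimethyl)silyl]oxy]benzaldehyde F3. The same chromium-mediated coupling with 9 then gives the stable mono-alcohol 1-[2,4-bis[[tert-butyl(dimethyl)silyl]oxy]-3-[(2Z)-1-hydroxy-3-methyl-5-[(4R)-2,2,5,5-tetramethyl-1,3-dioxolan-4-yl]pent-2-en-1-yl]phenyl]ethanone F4, which is silylated (TBSOTf, 2,6-lutidine) to rejoin the route at 19.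

The third is step 13. Ketone 23 is a β-hydroxy ketone with an enolisable C-2, so epimerisation, dehydration or retro-aldol can compete, and the acetyl ketone might be reduced as well. The fallback sets out from 22 and avoids the ketone altogether: the two C-3 epimers of 22 are separated by chromatography (they differ at a ring carbon next to C-2), and the (3S) epimer is 24 itself. This rejoins the route at 24 and makes no new compound, at the cost of the (3R) material.

Further compounds
F1 | step 11 | 1-[2,4-dihydroxy-3-[(S)-hydroxy[(2R,3S)-3-methyl-3-[2-[(4R)-2,2,5,5-tetramethyl-1,3-dioxolan-4-yl]ethyl]oxiran-2-yl]methyl]phenyl]ethanone | CC(=O)c1ccc(O)c([C@H](O)[C@H]2O[C@@]2(C)CC[C@H]3OC(C)(C)OC3(C)C)c1O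
F2 | step 11 | 1-[(2S,3S)-3,4-dihydroxy-2-[(2S)-2-hydroxy-4-[(4R)-2,2,5,5-tetramethyl-1,3-dioxolan-4-yl]butan-2-yl]-2,3-dihydro-1-benzofuran-5-yl]ethanone | CC1(C)O[C@H](CC[C@](C)(O)[C@H]2Oc3ccc(C(C)=O)c(O)c3[C@@H]2O)C(C)(C)O1
F3 | step 9 | 3-acetyl-2,6-bis[[tert-butyl(dimethyl)silyl]oxy]benzaldehyde | CC(=O)c1ccc(O[Si](C)(C)C(C)(C)C)c(C=O)c1O[Si](C)(C)C(C)(C)C
F4 | step 9 | 1-[2,4-bis[[tert-butyl(dimethyl)silyl]oxy]-3-[(2Z)-1-hydroxy-3-methyl-5-[(4R)-2,2,5,5-tetramethyl-1,3-dioxolan-4-yl]pent-2-en-1-yl]phenyl]ethanone | CC(=O)c1ccc(O[Si](C)(C)C(C)(C)C)c(C(O)/C=C(/C)CC[C@H]2OC(C)(C)OC2(C)C)c1O[Si](C)(C)C(C)(C)C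
F0 | step 13 | none | none
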